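Starting from the constants, I sort what happens in these flasks from fast to slow.

the same everywhere: substrate 0.10 M; solid reagent 0.110 M; time 10 h
- amber: temperature 85 °C
- teal: temperature 100 °C
- green: temperature 70 °C

* the flask with the highest amount of single product, in percent of the substrate charged ("all alike" if they lie within 1.5 percentage points) (amber / teal / green / all alike)
* final single product, as a percentage of the substrate charged, in amber
* final single product, as a percentage of the substrate charged, in teal
* final single product, as a percentage of the substrate charged, in green

    partner + other mono adduct → bis adduct + by-product (k1 = 0.15 M⁻¹ s⁻¹, Ea1 = 50.0 kJ mol⁻¹)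
    substrate + partner → single product + by-product (k2 = 0.079 M⁻¹ s⁻¹, Ea2 = 82.0 kJ mol⁻¹)
    single product ⇌ isomer of the product (K3 = 2.9, k3 = 1.1 × 10⁻⁴ s⁻¹, Ea3 = 110 kJ mol⁻¹, ΔH3 = −22.0 kJ mol⁻¹)
    substrate + partner → other mono adduct + by-product (k4 = 0.043 M⁻¹ s⁻¹, Ea4 = 87.0 kJ mol⁻¹)
    solid reagent ⇌ partner, rate k5*(cs5 - [partner]) while solid is left; crystals form when [partner] > cs5 (cs5 = 0.050 M, k5 = 3.8 × 10⁻⁴ s⁻¹)
    partner + single product → bis adduct + by-product (k6 = 0.033 M⁻¹ s⁻¹, Ea6 = 55.0 kJ mol⁻¹)
    (constants at 100 °C)

- given per volume of solution although it is solid: solid reagent
- the constants hold at 100 °C; other temperatures follow from the activation energies and enthalpies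
- at the start none of the solid reagent is in solution

The first rung is the loss of dissolved partner. In teal, at the starting substrate, a partner molecule lasts about 82.0 s, far shorter than the 1.61 h that the solid reagent needs even at its top dissolving rate, so [partner] stays low and the feed paces the adduct steps. Partner is the limiting reagent: 0.110 M is charged against 0.10 M of substrate, and each bis adduct costs two.

The rung I reckon last is the isomerisation. Its relaxation half-life is the time in which single product and isomer of the product, the pair, halve their distance from equilibrium: ln(2) divided by the sum of forward and back constants. In teal this is 1.30 h, shorter than the 10 h allowed, so the pair equilibrates and single product keeps 25.6% of it. In green it is 32.8 h, longer than the time allowed. There the forward constant is smaller than in teal by a factor of 22, which puts the equilibrium share of single product at 15.6%.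

Now the rule. Take the equilibrium share and add the remainder, halved once per relaxation half-life. For green this gives 83.9%, the kept share: the part of the pair still single product at the end, counting the pair as made at the start. For teal it gives 26.0%. I do not reckon how large the pair is, so I stop at shares. If the pairs are of like size, green holds more single product than teal, and I place amber, at its middle temperature, between the other two.

The forecast goes further and gives percentages: 19% in amber, 11% in teal and 27% in green, with green on top, on the ground that “so the coolest flask keeps the most”.

The simulation gives 17.8% in amber, 11.0% in teal and 27.0% in green, so green holds the most and the forecast stands within its tolerance.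

The pair in green comes to 31.7% of the substrate charged, and the kept share of that is 26.6%. In teal the pair is 42.2%, and its kept share is 11.0%. The neighbouring flask repeats green with 0.17 M of substrate at the same temperature, so I use the same kept share. Its pair is 26.6% of the substrate charged, which gives 22.3%, and that flask ends with 22.7% as single product.

The rate constants were chosen freely; the rest is arithmetic.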